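**Retrosynthetic overview**

1. The last step only frees the C5 and C7 hydroxyls of unit 1 (benzyl ethers, hydrogenolysis); before that, unit 2 is unfolded.
2. The strategy rests on unit 2, the 5,7-dihydroxychromen-4-one bonded through C2 to ring M (the central methoxybenzene). It carries oxygen on every second carbon of the chain C2–C3–C4–C4a–C5–C6–C7–C8–C8a: at C2 and C4 in the pyranone and at C5, C7 and C8a in its benzo ring, called ring D here (C4a, C5, C6, C7, C8, C8a). It is therefore one linear β-polycarbonyl chain primed by the ring M aroyl carbon.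
3. Cutting C4a–C8a (Claisen) and O1–C2 leads to a 6-substituted 4-hydroxy-2-pyrone whose lactone carbonyl is C8a and whose C2 is held as a methyl enol ether.
4. The chain is made by acylating the triacetic acid lactone dianion (C4a) with a ring M β-methoxyacrylate ester (C4). The biaryl bond between C8 of unit 1 and ring M comes from Suzuki–Miyaura coupling of 8-iodo-5,7-bis(benzyloxy)-4′-methoxyflavone with the ring M boronate.
5. Ring order: pyranone of unit 1 (chalcone to flavone), biaryl bond, then ring D and the pyranone of unit 2 in one flask.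

Key step: step 10

Remark: the target carries no axial descriptor, so the hindered biaryl axis between C8 of unit 1 and ring M is formed without control. The enol ether is drawn E, the isomer expected to prevail, and any Z isomer converges in step 10.

Abbreviation: ArM = 2-[5,7-bis(benzyloxy)-2-(4-methoxyphenyl)-4-oxo-4H-chromen-8-yl]-4-methoxyphenyl (ring M carrying protected unit 1).

**Route**

Step 1
Reactants: 1 2,4,6-trihydroxyacetophenone
Product: 2 1-[2,4-bis(benzyloxy)-6-hydroxyphenyl]ethanone
Conditions: BnBr (2.1 equiv), K2CO3, DMF, 0 °C to rt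
Reagents that add atoms: benzyl bromide, BrCc1ccccc1
Why: Williamson etherification in which the hydroxyl hydrogen-bonded to the acetyl carbonyl is the least nucleophilic, so two equivalents of benzyl bromide should leave exactly one ortho hydroxyl free.

Step 2
Reactants: 2 1-[2,4-bis(benzyloxy)-6-hydroxyphenyl]ethanone; 3 4-methoxybenzaldehyde
Product: 4 (2E)-1-[2,4-bis(benzyloxy)-6-hydroxyphenyl]-3-(4-methoxyphenyl)prop-2-en-1-one
Conditions: KOH (50 % aq), EtOH/THF, rt
Reagents that add atoms: none
Why: Claisen–Schmidt condensation of a methyl ketone with a non-enolisable aldehyde, the E alkene arising from base-mediated dehydration of the aldol under thermodynamic control.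

Step 3
Reactants: 4 (2E)-1-[2,4-bis(benzyloxy)-6-hydroxyphenyl]-3-(4-methoxyphenyl)prop-2-en-1-one
Product: 6 5,7-bis(benzyloxy)-2-(4-methoxyphenyl)-4H-chromen-4-one, via racemic flavanone 5 (not isolated)
Conditions: I2 (10 mol %), DMSO, 130 °C
Reagents that add atoms: none
Why: Iodine-catalysed oxidative cyclisation of a 2′-hydroxychalcone (oxa-Michael closure, α-iodination and loss of HI, with DMSO reoxidising the iodide), conditions that benzyl ethers are expected to survive.

Step 4
Reactants: 6 5,7-bis(benzyloxy)-2-(4-methoxyphenyl)-4H-chromen-4-one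
Product: 7 5,7-bis(benzyloxy)-8-iodo-2-(4-methoxyphenyl)-4H-chromen-4-one
Conditions: NIS (1.1 equiv), CF3CO2H (0.3 equiv), MeCN, 0 °C to rt, dark
Reagents that add atoms: N-iodosuccinimide, O=C1CCC(=O)N1I
Why: Electrophilic aromatic iodination, in which a 5-O-alkylated 5,7-dioxygenated flavone is expected to react at C8 (para to the C5 ether, flanked only by the C7 ether and the ring oxygen) and not at C6 (between two benzyloxy groups); the position is to be confirmed by HMBC and NOE before coupling.

Step 5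
Reactants: 8 2-bromo-4-methoxybenzoic acid
Product: 10 methyl 3-(2-bromo-4-methoxyphenyl)-3-oxopropanoate, via acyl imidazolide 9 (not isolated)
Conditions: CDI, THF, rt; then KO2CCH2CO2Me, MgCl2, Et3N, MeCN, rt to 50 °C; 1 M HCl work-up
Reagents that add atoms: potassium methyl malonate, COC(=O)CC(=O)[O-].[K+]; 1,1'-carbonyldiimidazole, O=C(n1ccnc1)n1ccnc1 (imidazolyl group of 9 only)
Why: Masamune–Brooks homologation, the magnesium enolate of the malonate half-ester being C-acylated by the imidazolide and decarboxylating to the β-keto ester under nearly neutral conditions.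

Step 6
Reactants: 10 methyl 3-(2-bromo-4-methoxyphenyl)-3-oxopropanoate
Product: 12 methyl (2E)-3-(2-bromo-4-methoxyphenyl)-3-methoxyprop-2-enoate, via dimethyl ketal 11 (not isolated)
Conditions: HC(OMe)3, H2SO4 (cat.), MeOH, reflux
Reagents that add atoms: trimethyl orthoformate, COC(OC)OC
Why: Acid-catalysed ketalisation with an orthoester followed by loss of methanol into conjugation with the ester, the standard conversion of a β-keto ester into its β-methoxyacrylate.

Step 7
Reactants: 12 methyl (2E)-3-(2-bromo-4-methoxyphenyl)-3-methoxyprop-2-enoate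
Product: 13 methyl (2E)-3-methoxy-3-[4-methoxy-2-(4,4,5,5-tetramethyl-1,3,2-dioxaborolan-2-yl)phenyl]prop-2-enoate
Conditions: B2pin2, PdCl2(dppf) (5 mol %), KOAc, 1,4-dioxane, 90 °C
Reagents that add atoms: bis(pinacolato)diboron, CC1(C)OB(OC1(C)C)B1OC(C)(C)C(C)(C)O1
Why: Miyaura borylation of an aryl bromide, with acetate as a base too weak to trigger Suzuki homocoupling or to touch the acrylate ester.

Step 8
Reactants: 7 5,7-bis(benzyloxy)-8-iodo-2-(4-methoxyphenyl)-4H-chromen-4-one; 13 methyl (2E)-3-methoxy-3-[4-methoxy-2-(4,4,5,5-tetramethyl-1,3,2-dioxaborolan-2-yl)phenyl]prop-2-enoate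
Product: 14 methyl (2E)-3-ArM-3-methoxyprop-2-enoate
Conditions: Pd(OAc)2 (5 mol %), SPhos (10 mol %), K3PO4, toluene/H2O (10:1), 90 °C
Reagents that add atoms: none
Why: Suzuki–Miyaura coupling with a bulky biaryl dialkylphosphine ligand, which is suited to the tri-ortho-substituted biaryl bond, under a phosphate base that should spare the vinylogous carbonate ester.

Step 9
Reactants: 14 methyl (2E)-3-ArM-3-methoxyprop-2-enoate; 15 4-hydroxy-6-methyl-2H-pyran-2-one (triacetic acid lactone)
Product: 17 6-[(3E)-4-ArM-4-methoxy-2-oxobut-3-en-1-yl]-4-hydroxy-2H-pyran-2-one, via dilithio triacetic acid lactone 16 (not isolated)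
Conditions: 15 (3 equiv), LiN(i-Pr)2 (6 equiv), THF, −78 to −20 °C; then 14, −78 to 0 °C; AcOH quench
Reagents that add atoms: none
Why: Claisen-type C-acylation of a polyanion, the methyl carbanion of dianion 16 being its most nucleophilic site and the product being held as an enolate, while the peri-shielded pyranone carbonyl of unit 1 and the fully substituted acrylate β-carbon are expected to be slower electrophiles than the ester at low temperature.

Step 10
Reactants: 17 6-[(3E)-4-ArM-4-methoxy-2-oxobut-3-en-1-yl]-4-hydroxy-2H-pyran-2-one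
Product: 20 5,7-bis(benzyloxy)-8-[2-(5,7-dihydroxy-4-oxo-4H-chromen-2-yl)-5-methoxyphenyl]-2-(4-methoxyphenyl)-4H-chromen-4-one, via open-chain methyl ester 18 (not isolated), via acylphloroglucinol 19 (not isolated)
Conditions: Mg(OMe)2 (8 equiv), MeOH, reflux, Ar; then 1 M HCl, rt
Reagents that add atoms: methanol, CO (ester methoxy group of 18 only; released again when ring D closes)
Why: Mg(OMe)2 methanolyses the lactone of 17 to the magnesium-chelated trioxo ester 18, whose C4a methylene (between the C5 ketone and the C4 carbonyl) is deprotonated and adds to the ester carbon C8a with loss of methoxide, and enolisation of the resulting cyclohexanetrione gives the phloroglucinol ring D of 19. The closest known reactions are the magnesium methoxide Claisen cyclisation of 6-(2-oxoalkyl)-4-hydroxy-2-pyrones to acylphloroglucinols and the ring closure of 2′-hydroxy-β-methoxychalcones to flavones. Ring D closes in a 6-(enolendo)-exo-trig mode (C4a–C8a bond), and the pyranone closes by 6-endo-trig addition of a ring D hydroxyl to C2 followed by loss of methanol (O1–C2 bond), in the basic medium or on acidification. No stereocentre is formed and the biaryl axis is left uncontrolled. The Claisen closure has to beat the aldol closure of C8 onto C4 (resorcylate) and attack of C6 on C2; chelation of the β-dicarbonyl units by magnesium, the ester oxidation level at C8a, and the enol ether (which makes C4 a weakly electrophilic vinylogous ester carbonyl, removes C3 as a carbanion site and leaves C2 a hindered β-alkoxy carbon) should all direct the chain to the C4a to C8a closure. Because C6 and C8 of ring D are both unsubstituted, the two hydroxyls flanking the acyl group are equivalent and closure through either gives the same 5,7-dihydroxychromone, and any transient methoxide opening of the unit 1 pyranone would be reclosed by the same acid treatment.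

Step 11
Reactants: 20 5,7-bis(benzyloxy)-8-[2-(5,7-dihydroxy-4-oxo-4H-chromen-2-yl)-5-methoxyphenyl]-2-(4-methoxyphenyl)-4H-chromen-4-one
Product: 21 5,7-dihydroxy-8-[2-(5,7-dihydroxy-4-oxo-4H-chromen-2-yl)-5-methoxyphenyl]-2-(4-methoxyphenyl)-4H-chromen-4-one
Conditions: H2 (1 atm), Pd/C (10 %), THF/MeOH, rt
Reagents that add atoms: none
Why: Hydrogenolysis of aryl benzyl ethers, which is fast compared with reduction of the flavone C2–C3 double bonds and leaves the two aryl methyl ethers untouched.

**Compound list**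

1 | 2,4,6-trihydroxyacetophenone | CC(=O)c1c(O)cc(O)cc1O | starting material
2 | 1-[2,4-bis(benzyloxy)-6-hydroxyphenyl]ethanone | CC(=O)c1c(O)cc(OCc2ccccc2)cc1OCc1ccccc1 | intermediate
3 | 4-methoxybenzaldehyde | COc1ccc(C=O)cc1 | starting material
4 | (2E)-1-[2,4-bis(benzyloxy)-6-hydroxyphenyl]-3-(4-methoxyphenyl)prop-2-en-1-one | COc1ccc(/C=C/C(=O)c2c(O)cc(OCc3ccccc3)cc2OCc2ccccc2)cc1 | intermediate
5 | racemic 5,7-bis(benzyloxy)-2-(4-methoxyphenyl)chroman-4-one (not isolated) | COc1ccc(C2CC(=O)c3c(OCc4ccccc4)cc(OCc4ccccc4)cc3O2)cc1 | intermediate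
6 | 5,7-bis(benzyloxy)-2-(4-methoxyphenyl)-4H-chromen-4-one | COc1ccc(-c2cc(=O)c3c(OCc4ccccc4)cc(OCc4ccccc4)cc3o2)cc1 | intermediate
7 | 5,7-bis(benzyloxy)-8-iodo-2-(4-methoxyphenyl)-4H-chromen-4-one | COc1ccc(-c2cc(=O)c3c(OCc4ccccc4)cc(OCc4ccccc4)c(I)c3o2)cc1 | intermediate
8 | 2-bromo-4-methoxybenzoic acid | COc1ccc(C(=O)O)c(Br)c1 | starting material
9 | (2-bromo-4-methoxyphenyl)(1H-imidazol-1-yl)methanone (not isolated) | COc1ccc(C(=O)n2ccnc2)c(Br)c1 | intermediate
10 | methyl 3-(2-bromo-4-methoxyphenyl)-3-oxopropanoate | COC(=O)CC(=O)c1ccc(OC)cc1Br | intermediate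
11 | methyl 3-(2-bromo-4-methoxyphenyl)-3,3-dimethoxypropanoate (not isolated) | COC(=O)CC(OC)(OC)c1ccc(OC)cc1Br | intermediate
12 | methyl (2E)-3-(2-bromo-4-methoxyphenyl)-3-methoxyprop-2-enoate | COC(=O)/C=C(/OC)c1ccc(OC)cc1Br | intermediate
13 | methyl (2E)-3-methoxy-3-[4-methoxy-2-(4,4,5,5-tetramethyl-1,3,2-dioxaborolan-2-yl)phenyl]prop-2-enoate | COC(=O)/C=C(/OC)c1ccc(OC)cc1B1OC(C)(C)C(C)(C)O1 | intermediate
14 | methyl (2E)-3-{2-[5,7-bis(benzyloxy)-2-(4-methoxyphenyl)-4-oxo-4H-chromen-8-yl]-4-methoxyphenyl}-3-methoxyprop-2-enoate | COC(=O)/C=C(/OC)c1ccc(OC)cc1-c1c(OCc2ccccc2)cc(OCc2ccccc2)c2c(=O)cc(-c3ccc(OC)cc3)oc12 | intermediate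
15 | 4-hydroxy-6-methyl-2H-pyran-2-one (triacetic acid lactone) | Cc1cc(O)cc(=O)o1 | starting material
16 | dilithium dianion of triacetic acid lactone (not isolated) | [Li+].[Li+].[CH2-]c1cc([O-])cc(=O)o1 | intermediate
17 | 6-[(3E)-4-{2-[5,7-bis(benzyloxy)-2-(4-methoxyphenyl)-4-oxo-4H-chromen-8-yl]-4-methoxyphenyl}-4-methoxy-2-oxobut-3-en-1-yl]-4-hydroxy-2H-pyran-2-one | O=C(Cc1cc(O)cc(=O)o1)/C=C(/OC)c1ccc(OC)cc1-c1c(OCc2ccccc2)cc(OCc2ccccc2)c2c(=O)cc(-c3ccc(OC)cc3)oc12 | intermediate
18 | methyl (8E)-9-{2-[5,7-bis(benzyloxy)-2-(4-methoxyphenyl)-4-oxo-4H-chromen-8-yl]-4-methoxyphenyl}-9-methoxy-3,5,7-trioxonon-8-enoate (not isolated, drawn in the keto form) | COC(=O)CC(=O)CC(=O)CC(=O)/C=C(/OC)c1ccc(OC)cc1-c1c(OCc2ccccc2)cc(OCc2ccccc2)c2c(=O)cc(-c3ccc(OC)cc3)oc12 | intermediate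
19 | (2E)-3-{2-[5,7-bis(benzyloxy)-2-(4-methoxyphenyl)-4-oxo-4H-chromen-8-yl]-4-methoxyphenyl}-3-methoxy-1-(2,4,6-trihydroxyphenyl)prop-2-en-1-one (not isolated) | O=C(/C=C(/OC)c1ccc(OC)cc1-c1c(OCc2ccccc2)cc(OCc2ccccc2)c2c(=O)cc(-c3ccc(OC)cc3)oc12)c1c(O)cc(O)cc1O | intermediate
20 | 5,7-bis(benzyloxy)-8-[2-(5,7-dihydroxy-4-oxo-4H-chromen-2-yl)-5-methoxyphenyl]-2-(4-methoxyphenyl)-4H-chromen-4-one | COc1ccc(-c2cc(=O)c3c(OCc4ccccc4)cc(OCc4ccccc4)c(-c4cc(OC)ccc4-c4cc(=O)c5c(O)cc(O)cc5o4)c3o2)cc1 | intermediate
21 | 5,7-dihydroxy-8-[2-(5,7-dihydroxy-4-oxo-4H-chromen-2-yl)-5-methoxyphenyl]-2-(4-methoxyphenyl)-4H-chromen-4-one (CNP0394081.0) | COc1ccc(-c2cc(=O)c3c(O)cc(O)c(-c4cc(OC)ccc4-c4cc(=O)c5c(O)cc(O)cc5o4)c3o2)cc1 | target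

**Step count**

Total: 11 steps. Longest linear sequence: 8 steps (steps 1, 2, 3, 4, 8, 9, 10, 11).

**Steps most likely to fail and fallbacks**

Step 9. The dianion may add to the pyranone carbonyl of unit 1 or displace methoxide at the acrylate β-carbon, or the deactivated ester may not react before the dianion decomposes on warming. The fallback assembles the chain without a strongly basic polyanion and sets out from 14. Hydrolysis with Me3SnOH in 1,2-dichloroethane at 80 °C should give the acid (2E)-3-ArM-3-methoxyprop-2-enoic acid F1. Treatment with 1-chloro-N,N,2-trimethylprop-1-en-1-amine in CH2Cl2 at 0 °C should give the acid chloride (2E)-3-ArM-3-methoxyprop-2-enoyl chloride F2 under neutral conditions. The acid chloride is then combined with 1-methoxy-1,3,5-tris(trimethylsilyloxy)hexa-1,3,5-triene (the tris-silyl enol ether of methyl 3,5-dioxohexanoate) in CH2Cl2 at −78 to 20 °C, a Mukaiyama-type acylation at the terminal carbon of the kind established for silyl dienol ethers with unsaturated acid chlorides. Mild aqueous acid work-up removes the silyl groups, and the route is rejoined at open-chain ester 18, which is taken crude into the Mg(OMe)2 treatment of step 10.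

Step 10. The chain may fold through the aldol closure of C8 onto C4 instead of the Claisen closure, the lactone may be methanolysed without ring closure, or unit 1 may be degraded on long exposure to methoxide. The fallback builds unit 2 from a preformed phloroglucinol ring and sets out from iodide 7. Suzuki–Miyaura coupling with commercial (2-formyl-5-methoxyphenyl)boronic acid under the conditions of step 8 should give the aldehyde 2-[5,7-bis(benzyloxy)-2-(4-methoxyphenyl)-4-oxo-4H-chromen-8-yl]-4-methoxybenzaldehyde F3. Claisen–Schmidt condensation of this aldehyde with acetophenone 2 (KOH, EtOH/THF, rt) should give the 2′-hydroxychalcone F4. Oxidative cyclisation as in step 3 (I2 cat., DMSO, 130 °C) should give the biflavone tetrabenzyl ether F5. Hydrogenolysis as in step 11 rejoins the route at target 21.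

Step 4. Iodination may occur at C6 or at C3 of the pyranone instead of C8, or run on to a di-iodide, giving isomers that are hard to separate. The fallback introduces iodine before the pyranone exists and sets out from acetophenone 2. Iodination ortho to the only free phenol with benzyltrimethylammonium dichloroiodate and NaHCO3 in CH2Cl2/MeOH at rt should give 1-[4,6-bis(benzyloxy)-2-hydroxy-3-iodophenyl]ethanone F6. Claisen–Schmidt condensation with aldehyde 3 should give the iodochalcone F7. Cyclisation with I2 (cat.) in DMSO at 130 °C rejoins the route at 7, since the phenol oxygen next to the iodine becomes O1 and the iodinated carbon becomes C8.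

**Further compounds**

F1 | step 9 | (2E)-3-{2-[5,7-bis(benzyloxy)-2-(4-methoxyphenyl)-4-oxo-4H-chromen-8-yl]-4-methoxyphenyl}-3-methoxyprop-2-enoic acid | OC(=O)/C=C(/OC)c1ccc(OC)cc1-c1c(OCc2ccccc2)cc(OCc2ccccc2)c2c(=O)cc(-c3ccc(OC)cc3)oc12
F2 | step 9 | (2E)-3-{2-[5,7-bis(benzyloxy)-2-(4-methoxyphenyl)-4-oxo-4H-chromen-8-yl]-4-methoxyphenyl}-3-methoxyprop-2-enoyl chloride | ClC(=O)/C=C(/OC)c1ccc(OC)cc1-c1c(OCc2ccccc2)cc(OCc2ccccc2)c2c(=O)cc(-c3ccc(OC)cc3)oc12
F3 | step 10 | 2-[5,7-bis(benzyloxy)-2-(4-methoxyphenyl)-4-oxo-4H-chromen-8-yl]-4-methoxybenzaldehyde | COc1ccc(C=O)c(-c2c(OCc3ccccc3)cc(OCc3ccccc3)c3c(=O)cc(-c4ccc(OC)cc4)oc23)c1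
F4 | step 10 | (2E)-1-[2,4-bis(benzyloxy)-6-hydroxyphenyl]-3-{2-[5,7-bis(benzyloxy)-2-(4-methoxyphenyl)-4-oxo-4H-chromen-8-yl]-4-methoxyphenyl}prop-2-en-1-one | COc1ccc(/C=C/C(=O)c2c(O)cc(OCc3ccccc3)cc2OCc2ccccc2)c(-c2c(OCc3ccccc3)cc(OCc3ccccc3)c3c(=O)cc(-c4ccc(OC)cc4)oc23)c1
F5 | step 10 | 5,7-bis(benzyloxy)-8-{2-[5,7-bis(benzyloxy)-4-oxo-4H-chromen-2-yl]-5-methoxyphenyl}-2-(4-methoxyphenyl)-4H-chromen-4-one | COc1ccc(-c2cc(=O)c3c(OCc4ccccc4)cc(OCc4ccccc4)c(-c4cc(OC)ccc4-c4cc(=O)c5c(OCc6ccccc6)cc(OCc6ccccc6)cc5o4)c3o2)cc1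
F6 | step 4 | 1-[4,6-bis(benzyloxy)-2-hydroxy-3-iodophenyl]ethanone | CC(=O)c1c(O)c(I)c(OCc2ccccc2)cc1OCc1ccccc1
F7 | step 4 | (2E)-1-[4,6-bis(benzyloxy)-2-hydroxy-3-iodophenyl]-3-(4-methoxyphenyl)prop-2-en-1-one | COc1ccc(/C=C/C(=O)c2c(O)c(I)c(OCc3ccccc3)cc2OCc2ccccc2)cc1
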